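## Retrosynthetic overview
1. Two bonds are cut together: O1–C8a (ring C, cyclodehydration) and C4a–C5 (ring A, acylketene 6π closure). The flavanone then unfolds to an acyclic tert-butyl (S)-9-aryl-9-silyloxy-2-prenyl-3,5,7-trioxononanoate. Ring B is bought.
2. The prenyl group sits next to the ester carbon, and the carbinol oxygen can reach only one ketone (the future C8a). The chain order therefore fixes the 6-prenyl pattern and excludes the 8-prenyl isomer.
3. The chain is cut by a Claisen disconnection at C4–C4a. This gives the trilithio salt of tert-butyl 2-prenyl-3,5-dioxohexanoate and an (S)-β-silyloxy methyl ester.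
4. The β-silyloxy ester comes from a catalytic asymmetric Mukaiyama aldol on C-prenylated 4-hydroxybenzaldehyde, which sets C2. The diketo ester comes from tert-butyl acetoacetate by α-prenylation and then γ-acetylation.
5. In the forward direction ring C closes first, ring A closes next in the same flask, and the 4'-phenol is released last.

Conventions: TBS = tert-butyldimethylsilyl. Prenyl = 3-methylbut-2-en-1-yl. O1, C2 … C8a are flavanone atom numbers.

Assumption: the (S)-disulfonimide in step 2 is taken as the antipode that directs attack to the Si face of the aldehyde. If the sense is opposite, the equally available (R)-catalyst is used and nothing else changes.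

## Route

Step 1
Reactants: 1 4-hydroxybenzaldehyde; 2 prenyl bromide (1-bromo-3-methylbut-2-ene)
Product: 3 4-hydroxy-3-prenylbenzaldehyde
Conditions: KOH (1.1 equiv), H2O, 23 °C, 20 h
Reagents that add atoms: prenyl bromide (2), CC(C)=CCBr
Why: This is C-alkylation of an ambident phenoxide, in which water hydrogen-bonds the oxygen so the soft allylic bromide is taken by the ortho carbon (para is blocked by CHO), and the O-prenyl and diprenyl by-products are removed by chromatography.

Step 2
Reactants: 3 4-hydroxy-3-prenylbenzaldehyde; 4 1-(tert-butyldimethylsilyloxy)-1-methoxyethene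
Product: 6 methyl (3S)-3-(tert-butyldimethylsilyloxy)-3-[4-(tert-butyldimethylsilyloxy)-3-prenylphenyl]propanoate, via O-TBS aldehyde 5 (not isolated)
Conditions: 4 (1.1 equiv), CH2Cl2, 23 °C, 1 h; then Et2O, (S)-3,3'-bis[3,5-bis(trifluoromethyl)phenyl]-1,1'-binaphthyl-2,2'-disulfonimide (2 mol %), 4 (1.3 equiv), −78 °C
Reagents that add atoms: ketene silyl acetal (4), C=C(OC)O[Si](C)(C)C(C)(C)C
Why: The ketene silyl acetal first silylates the phenol under neutral conditions, and a disulfonimide-catalysed asymmetric Mukaiyama aldol with silyl transfer follows, in which the chiral counter-anion of the silylated aldehyde shields the Re face so that 4 adds to the Si face and sets the (S)-carbinol (future C2) directly as its TBS ether.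

Step 3
Reactants: 7 tert-butyl acetoacetate; 2 prenyl bromide
Product: 8 tert-butyl 2-acetyl-5-methylhex-4-enoate (racemic)
Conditions: 7 (1.2 equiv), NaH (1.1 equiv), THF, 0 °C; 2, 0→23 °C
Reagents that add atoms: prenyl bromide (2), CC(C)=CCBr
Why: This is an acetoacetic ester alkylation (SN2 of the sodium enolate on the primary allylic bromide) in which a slight excess of 7 suppresses dialkylation, and the new centre is racemic and becomes sp2 in step 6.

Step 4
Reactants: 8 tert-butyl 2-acetyl-5-methylhex-4-enoate; 9 N-methoxy-N-methylacetamide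
Product: 10 tert-butyl 2-prenyl-3,5-dioxohexanoate (racemic, keto–enol mixture)
Conditions: LiN(iPr)2 (2.2 equiv), THF, −78→0 °C; 9 (1.1 equiv), −78→0 °C; AcOH quench
Reagents that add atoms: N-methoxy-N-methylacetamide (9), CC(=O)N(C)OC
Why: This is a Weiler-type dianion acylation, in which the more basic γ-carbanion of the dilithio β-keto ester attacks the Weinreb amide and the chelated tetrahedral adduct blocks over-addition and proton exchange until the quench.

Step 5
Reactants: 10 tert-butyl 2-prenyl-3,5-dioxohexanoate; 6 methyl (3S)-3-(tert-butyldimethylsilyloxy)-3-[4-(tert-butyldimethylsilyloxy)-3-prenylphenyl]propanoate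
Product: 11 tert-butyl (9S)-9-(tert-butyldimethylsilyloxy)-9-[4-(tert-butyldimethylsilyloxy)-3-prenylphenyl]-3,5,7-trioxo-2-prenylnonanoate (C2 epimers, keto–enol mixture)
Conditions: 10 (2.2 equiv), LiN(iPr)2 (6.8 equiv), THF, 0 °C, 1 h; 6 (1 equiv), −78→−10 °C; AcOH, −78 °C
Reagents that add atoms: none
Why: This is a Claisen-type acylation of a Harris polyanion, in which only the terminal and most basic carbanion of the trilithio salt is acylated by the methyl ester, the excess trianion absorbs the new acidic proton, and no bond to the carbinol carbon is touched so (S) is kept.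

Step 6
Reactants: 11 tert-butyl (9S)-9-(tert-butyldimethylsilyloxy)-9-[4-(tert-butyldimethylsilyloxy)-3-prenylphenyl]-3,5,7-trioxo-2-prenylnonanoate
Product: 15 target, via dihydropyranone 12 (not isolated), via acylketene 13 (not isolated), via O-TBS flavanone 14 (not isolated)
Conditions: (a) HF·pyridine, pyridine, THF, 0 °C, PTFE flask, then strip with toluene; (b) toluene (5 mM), 110 °C, 12 h; (c) concentrate, Et3N·3HF, MeCN, 23 °C
Reagents that add atoms: none
Why: Proposed new method: acidic fluoride cleaves the alkyl silyl ether at Si–O (the aryl silyl ether reacts much more slowly and the C2–O bond is never broken, so (S) is retained), and the freed hydroxyl condenses with the C8a ketone as in the known acid cyclodehydration of δ-hydroxy-β-diketones to 2,3-dihydro-4H-pyran-4-ones (ring C, 12), which also ties up the only enol oxygen that could have lactonised to a 2-pyrone; heating then expels tert-butanol from the β-keto tert-butyl ester (the acylketene pathway of transacetoacetylation), and acylketene 13, a dienylketene in its enol form, joins C5 to the nucleophilic enol-ether carbon C4a by 6π electrocyclisation and tautomerisation (ring A, 14), the closest known reaction types being the last stage of the Danheiser benzannulation and the biomimetic Claisen cyclisation of 3,5,7-triketo esters to acylphloroglucinols; since O1 is already on C8a and the prenyl group sits on the ketene carbon only the 6-prenyl isomer can form, and the weakly acidic Et3N·3HF finally frees the 4'-phenol without the base-induced ring opening that racemises flavanones.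

## Compound list
1 | 4-hydroxybenzaldehyde | O=Cc1ccc(O)cc1 | starting material
2 | prenyl bromide (1-bromo-3-methylbut-2-ene) | CC(C)=CCBr | starting material
3 | 4-hydroxy-3-(3-methylbut-2-en-1-yl)benzaldehyde | CC(C)=CCc1cc(C=O)ccc1O | intermediate
4 | 1-(tert-butyldimethylsilyloxy)-1-methoxyethene | C=C(OC)O[Si](C)(C)C(C)(C)C | starting material
5 | 4-(tert-butyldimethylsilyloxy)-3-(3-methylbut-2-en-1-yl)benzaldehyde | CC(C)=CCc1cc(C=O)ccc1O[Si](C)(C)C(C)(C)C | intermediate
6 | methyl (3S)-3-(tert-butyldimethylsilyloxy)-3-[4-(tert-butyldimethylsilyloxy)-3-(3-methylbut-2-en-1-yl)phenyl]propanoate | COC(=O)C[C@H](O[Si](C)(C)C(C)(C)C)c1ccc(O[Si](C)(C)C(C)(C)C)c(CC=C(C)C)c1 | intermediate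
7 | tert-butyl acetoacetate | CC(=O)CC(=O)OC(C)(C)C | starting material
8 | tert-butyl 2-acetyl-5-methylhex-4-enoate (racemic) | CC(=O)C(CC=C(C)C)C(=O)OC(C)(C)C | intermediate
9 | N-methoxy-N-methylacetamide | CC(=O)N(C)OC | starting material
10 | tert-butyl 2-(3-methylbut-2-en-1-yl)-3,5-dioxohexanoate (racemic) | CC(=O)CC(=O)C(CC=C(C)C)C(=O)OC(C)(C)C | intermediate
11 | tert-butyl (9S)-9-(tert-butyldimethylsilyloxy)-9-[4-(tert-butyldimethylsilyloxy)-3-(3-methylbut-2-en-1-yl)phenyl]-2-(3-methylbut-2-en-1-yl)-3,5,7-trioxononanoate (both C2 epimers) | CC(C)=CCC(C(=O)OC(C)(C)C)C(=O)CC(=O)CC(=O)C[C@H](O[Si](C)(C)C(C)(C)C)c1ccc(O[Si](C)(C)C(C)(C)C)c(CC=C(C)C)c1 | intermediate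
12 | tert-butyl 4-{(2S)-2-[4-(tert-butyldimethylsilyloxy)-3-(3-methylbut-2-en-1-yl)phenyl]-4-oxo-3,4-dihydro-2H-pyran-6-yl}-2-(3-methylbut-2-en-1-yl)-3-oxobutanoate (both side-chain epimers) | CC(C)=CCC(C(=O)OC(C)(C)C)C(=O)CC1=CC(=O)C[C@H](O1)c2ccc(O[Si](C)(C)C(C)(C)C)c(CC=C(C)C)c2 | intermediate
13 | (2S)-2-[4-(tert-butyldimethylsilyloxy)-3-(3-methylbut-2-en-1-yl)phenyl]-6-[6-methyl-2-oxo-3-(oxomethylidene)hept-5-en-1-yl]-2,3-dihydro-4H-pyran-4-one (acylketene) | O=C=C(CC=C(C)C)C(=O)CC1=CC(=O)C[C@H](O1)c2ccc(O[Si](C)(C)C(C)(C)C)c(CC=C(C)C)c2 | intermediate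
14 | (2S)-2-[4-(tert-butyldimethylsilyloxy)-3-(3-methylbut-2-en-1-yl)phenyl]-5,7-dihydroxy-6-(3-methylbut-2-en-1-yl)-2,3-dihydro-4H-chromen-4-one | CC(C)=CCc1cc([C@@H]2CC(=O)c3c(cc(O)c(CC=C(C)C)c3O)O2)ccc1O[Si](C)(C)C(C)(C)C | intermediate
15 | (2S)-5,7-dihydroxy-2-[4-hydroxy-3-(3-methylbut-2-en-1-yl)phenyl]-6-(3-methylbut-2-en-1-yl)-2,3-dihydro-4H-chromen-4-one | CC(C)=CCc1cc([C@@H]2CC(=O)c3c(cc(O)c(CC=C(C)C)c3O)O2)ccc1O | target

## Step count and weak points
Total steps: 6. Longest linear sequence: 4 (steps 1, 2, 5, 6). The branch through steps 3, 4, 5, 6 is equally long.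

**Step 6 is the most likely to fail.** Possible causes:
- Dehydration to ring C may be incomplete before ketene formation, which would leak material to a 2-pyrone.
- Loss of tert-butanol from the α-substituted ester may be slow.
- The ketene may oligomerise.

The fallback sets out from 11 and comes back at 14. It closes the two rings separately and makes the ketene chemically instead of thermally. Stage (a) is worked up and dihydropyranone 12 is isolated. ZnBr2 in CH2Cl2 removes the tert-butyl group to give 4-{(2S)-2-[4-(tert-butyldimethylsilyloxy)-3-prenylphenyl]-4-oxo-3,4-dihydro-2H-pyran-6-yl}-3-oxo-2-prenylbutanoic acid F1. N,N'-Diisopropylcarbodiimide at 0 °C in dilute CH2Cl2 collapses the O-acylisourea of this β-keto acid to acylketene 13, about a hundred degrees below the thermolysis temperature. Ring A then closes to 14, which is desilylated with Et3N·3HF as in the route.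

**Step 5 is the second risk.** The trianion may enolise ester 6, and β-elimination of silanolate would then give the cinnamate. The fallback sets out from 6 and comes back at 11. It replaces the acylation by an aldol addition followed by oxidation. iBu2AlH at −78 °C reduces the ester to (3S)-3-(tert-butyldimethylsilyloxy)-3-[4-(tert-butyldimethylsilyloxy)-3-prenylphenyl]propanal F2. The trilithio salt of 10 adds to this far more electrophilic partner at −78 °C, giving tert-butyl (9S)-9-(tert-butyldimethylsilyloxy)-9-[4-(tert-butyldimethylsilyloxy)-3-prenylphenyl]-7-hydroxy-3,5-dioxo-2-prenylnonanoate F3 as carbinol epimers. Dess–Martin periodinane oxidises the new carbinol to the C7 ketone of 11.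

**Step 2 is the third risk.** The enantioselectivity may be only moderate with an acetate-derived ketene acetal on this electron-rich aldehyde. The fallback sets out from 3 and comes back at 6. It sets the stereocentre by ketone reduction instead of C–C bond formation.
- TBSCl and imidazole give 5 as an isolated compound.
- SnCl2-catalysed Roskamp homologation with methyl diazoacetate gives methyl 3-[4-(tert-butyldimethylsilyloxy)-3-prenylphenyl]-3-oxopropanoate F4.
- Asymmetric transfer hydrogenation with RuCl(p-cymene)[(S,S)-TsDPEN] in HCO2H/Et3N leaves the prenyl alkene untouched. It gives methyl (3S)-3-hydroxy-3-[4-(tert-butyldimethylsilyloxy)-3-prenylphenyl]propanoate F5.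
- TBSCl and imidazole convert F5 into 6.

## Further compounds
F1 | step 6 | 4-{(2S)-2-[4-(tert-butyldimethylsilyloxy)-3-(3-methylbut-2-en-1-yl)phenyl]-4-oxo-3,4-dihydro-2H-pyran-6-yl}-2-(3-methylbut-2-en-1-yl)-3-oxobutanoic acid | CC(C)=CCC(C(=O)O)C(=O)CC1=CC(=O)C[C@H](O1)c2ccc(O[Si](C)(C)C(C)(C)C)c(CC=C(C)C)c2
F2 | step 5 | (3S)-3-(tert-butyldimethylsilyloxy)-3-[4-(tert-butyldimethylsilyloxy)-3-(3-methylbut-2-en-1-yl)phenyl]propanal | O=CC[C@H](O[Si](C)(C)C(C)(C)C)c1ccc(O[Si](C)(C)C(C)(C)C)c(CC=C(C)C)c1
F3 | step 5 | tert-butyl (9S)-9-(tert-butyldimethylsilyloxy)-9-[4-(tert-butyldimethylsilyloxy)-3-(3-methylbut-2-en-1-yl)phenyl]-7-hydroxy-2-(3-methylbut-2-en-1-yl)-3,5-dioxononanoate | CC(C)=CCC(C(=O)OC(C)(C)C)C(=O)CC(=O)CC(O)C[C@H](O[Si](C)(C)C(C)(C)C)c1ccc(O[Si](C)(C)C(C)(C)C)c(CC=C(C)C)c1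
F4 | step 2 | methyl 3-[4-(tert-butyldimethylsilyloxy)-3-(3-methylbut-2-en-1-yl)phenyl]-3-oxopropanoate | COC(=O)CC(=O)c1ccc(O[Si](C)(C)C(C)(C)C)c(CC=C(C)C)c1
F5 | step 2 | methyl (3S)-3-hydroxy-3-[4-(tert-butyldimethylsilyloxy)-3-(3-methylbut-2-en-1-yl)phenyl]propanoate | COC(=O)C[C@H](O)c1ccc(O[Si](C)(C)C(C)(C)C)c(CC=C(C)C)c1
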